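The data stem from a simulated flask with constants of no real substance; noise was put on by code.

Your colleague at the bench charges substrate at 0.30 M and wants the ring and the open dimer at 10 min.

| flask | substrate | remark | time |
|---|---|---|---|
| summer | 0.20 M | run made earlier |  |
| winter | 0.45 M | run made earlier |  |
| flask | 0.30 M |  | 10 min |

| run | time / min | ring / % | open dimer / % |
|---|---|---|---|
| summer | 2.50 | 16.3 | 36.8 |
| summer | 5.00 | 21.4 | 44.7 |
| summer | 8.00 | 23.1 | 47.9 |
| summer | 10.0 | 24.2 | 49.4 |
| summer | 12.0 | 24.6 | 50.0 |
| winter | 1.00 | 7.4 | 41.8 |
| winter | 2.00 | 10.9 | 53.7 |
| winter | 3.00 | 13.8 | 57.1 |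
| winter | 6.00 | 16.8 | 63.1 |
| winter | 12.0 | 17.1 | 65.6 |

(scatter of a reading: 0.5 percentage points)

1. amount of ring in the flask at 10 min, in percent of the substrate charged
2. amount of open dimer in the flask at 10 min, in percent of the substrate charged

- a species is counted by the substrate in it: one open dimer counts as two
- the analysis behind the earlier runs scatters by 0.5 percentage points, standard deviation
- a reading or a percentage of ring counts all its forms, free or not

Read each run by its split: open dimer over ring, both as fractions of the charge. Even shares, a split of 1, are the zero of the scale. At 12.0 min both runs stand above it: summer at 2.03, winter at 3.84. Summer's split at 10.0 min was already 2.04, so you can carry a split read near that time over to a flask read at 10 min.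

The bench rule sets a route using two substrate against a route using one, and says the split grows in proportion to the charge. Try it. Winter's charge is 2.25 times summer's, but its split is 1.89 times summer's. To obey the rule, winter's ring would have to read 14.3%; it reads 17.1%, with a scatter of 0.5 percentage points. So the rule already stops working between these two runs.

Keep the measured steepness instead: the logarithm of the split ratio over the logarithm of the charge ratio, 0.783, where the rule would have 1. For this flask my reckoning gives a split of 2.79, a ratio and no amounts.

The forecast says ring 20.8% and open dimer 57.8%, a split of 2.78, and expects that “the ring sits slightly high”.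

The flask gives ring 20.5% and open dimer 57.4%, a split of 2.80, and both forecast values stand within the tolerance. Behind it runs this scheme:

    substrate → ring (k = 0.00191 s⁻¹)
    2 substrate → open dimer (k = 0.0173 M⁻¹ s⁻¹)
    ring ⇌ isomer of the product (K = 1.50, k = 0.00181 s⁻¹)
    substrate + ring ⇌ idle adduct, settled at all times (K = 28.6 M⁻¹)
    crystals ⇌ ring, rate k5*(cs5 - [ring]) while solid is left; crystals form when [ring] > cs5 (solubility = 0.260 M, k = 0.0580 s⁻¹)

Going down in charge from this flask, ring has moved by 5 points at 0.171 M. The neighbour flask sits just above that mark at 0.18 M, read at the same time. The steepness gives it a split of 1.87, and it holds ring 25.0% and open dimer 47.2%, a split of 1.89.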